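**Plan**
- Retrosynthesis: the six phenols are masked as benzyl ethers, the flavone pyranone ring C'' is opened at O1''–C2'' to a 1,3-diketone, and the C3–C3'' bond is then cut. This gives a (2S)-flavanone enol silane and a 2-bromo-1,3-diketone, both traced to one acetophenone.
- Enabling feature: C4(=O)–C3–C3''–C4''(=O) is a 1,4-diketone, so C3 and C3'' are both enol carbons. With ring C'' open, C3'' lies between two aroyl groups and gives an electrophilic radical that adds to the C3=C4 enol ether of ring C.
- This is a redox-neutral form of the oxidative C3–C3'' union of two C15 units presumed in the biosynthesis of 3,3''-biflavonoids.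
- Forward: acetophenone → chromone → ring C by asymmetric conjugate arylation → enol silane; acetophenone → MOM ether → Claisen condensation → bromide; union and closure of ring C'' in one flask; hydrogenolysis.
- Stereochemistry: C2 (S) from the chiral rhodium catalyst; C3 (R) from radical attack anti to the C2 aryl group and from the trans-diequatorial preference of ring C.

Key step: step 7

Assumption: the target is the 2,3-trans (2S,3R) isomer that its SMILES encodes, and acetophenone 1 is taken as purchased (otherwise one benzylation from 2',4',6'-trihydroxyacetophenone).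

**Step 1**
Reactants: 1 1-[2,4-bis(benzyloxy)-6-hydroxyphenyl]ethan-1-one
Product: 3 5,7-bis(benzyloxy)-4H-chromen-4-one, via enaminone 2 (not isolated)
Conditions: DMF-DMA, toluene, 100 °C; then conc. HCl, CH2Cl2, 40 °C
Reagents that add atoms: N,N-dimethylformamide dimethyl acetal, COC(OC)N(C)C
Why: Condensation of the methyl ketone with the amide acetal gives enaminone 2, and acid then drives 6-endo-trig addition of the phenol oxygen to the β-carbon and loss of dimethylamine (enaminone route to chromones).

**Step 2**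
Reactants: 3 5,7-bis(benzyloxy)-4H-chromen-4-one; 4 [4-(benzyloxy)phenyl]boronic acid
Product: 5 (2S)-5,7-bis(benzyloxy)-2-[4-(benzyloxy)phenyl]-2,3-dihydro-4H-chromen-4-one
Conditions: [Rh(OH)((S)-MeO-F12-BIPHEP)]2 (1 mol% Rh), toluene/H2O, 25 °C, no added base
Reagents that add atoms: none
Why: Rhodium-catalysed asymmetric 1,4-addition of an arylboronic acid (Hayashi–Miyaura reaction) to the C2=C3 bond of the chromone, in which the chiral bisphosphine on the aryl-rhodium species selects the face of C2 and so sets C2 as S (the (S)-ligand is expected to do this by the model that holds for cyclic enones, the (R)-ligand being used otherwise), while the base-free medium keeps the product from ring-opening to the chalcone.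

**Step 3**
Reactants: 5 (2S)-5,7-bis(benzyloxy)-2-[4-(benzyloxy)phenyl]-2,3-dihydro-4H-chromen-4-one
Product: 6 {[(2S)-5,7-bis(benzyloxy)-2-[4-(benzyloxy)phenyl]-2H-chromen-4-yl]oxy}(tert-butyl)dimethylsilane
Conditions: TBSOTf, Et3N, CH2Cl2, 0 °C
Reagents that add atoms: tert-butyldimethylsilyl trifluoromethanesulfonate, CC(C)(C)[Si](C)(C)OS(=O)(=O)C(F)(F)F
Why: Soft enolisation (O-silylation of the C4 carbonyl followed by removal of a C3 proton by the amine) gives the silyl enol ether without a free enolate, so that β-elimination of the ring oxygen cannot scramble C2.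

**Step 4**
Reactants: 1 1-[2,4-bis(benzyloxy)-6-hydroxyphenyl]ethan-1-one
Product: 7 1-[2,4-bis(benzyloxy)-6-(methoxymethoxy)phenyl]ethan-1-one
Conditions: MOMCl, i-Pr2NEt, CH2Cl2, 0 to 40 °C
Reagents that add atoms: chloromethyl methyl ether, COCCl
Why: O-Alkylation of the chelated phenol with the chloromethyl ether gives an acetal that survives the basic and radical steps and is removed by acid exactly when its oxygen is needed as O1''.

**Step 5**
Reactants: 7 1-[2,4-bis(benzyloxy)-6-(methoxymethoxy)phenyl]ethan-1-one; 8 methyl 4-(benzyloxy)benzoate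
Product: 9 1-[2,4-bis(benzyloxy)-6-(methoxymethoxy)phenyl]-3-[4-(benzyloxy)phenyl]propane-1,3-dione
Conditions: NaH, THF, reflux; then AcOH
Reagents that add atoms: none
Why: Crossed Claisen condensation of the sodium enolate of the methyl ketone with a non-enolisable aryl ester, pulled to completion by deprotonation of the 1,3-diketone formed.

**Step 6**
Reactants: 9 1-[2,4-bis(benzyloxy)-6-(methoxymethoxy)phenyl]-3-[4-(benzyloxy)phenyl]propane-1,3-dione
Product: 10 1-[2,4-bis(benzyloxy)-6-(methoxymethoxy)phenyl]-3-[4-(benzyloxy)phenyl]-2-bromopropane-1,3-dione (racemic)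
Conditions: NBS, CH2Cl2, 0 °C
Reagents that add atoms: N-bromosuccinimide, O=C1CCC(=O)N1Br
Why: Electrophilic bromination of the enol of the 1,3-diketone at its central carbon, which reacts much faster than the acyl-deactivated aryl ether rings.

**Step 7**
Reactants: 6 {[(2S)-5,7-bis(benzyloxy)-2-[4-(benzyloxy)phenyl]-2H-chromen-4-yl]oxy}(tert-butyl)dimethylsilane; 10 1-[2,4-bis(benzyloxy)-6-(methoxymethoxy)phenyl]-3-[4-(benzyloxy)phenyl]-2-bromopropane-1,3-dione
Product: 12 (2S,3R)-5,7-bis(benzyloxy)-3-{5,7-bis(benzyloxy)-2-[4-(benzyloxy)phenyl]-4-oxo-4H-chromen-3-yl}-2-[4-(benzyloxy)phenyl]-2,3-dihydro-4H-chromen-4-one, via triketone 11 (not isolated)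
Conditions: fac-Ir(ppy)3 (1 mol%), 2,6-lutidine, MeCN/CH2Cl2, blue LEDs, 25 °C; then HCl, MeOH/THF, 50 °C
Reagents that add atoms: none
Why: The excited Ir(III) catalyst should reduce the C–Br bond of 10 to bromide and the electrophilic 1,3-diketon-2-yl radical, which adds to the electron-rich C3=C4 enol ether of 6 at C3 (leaving a C4 radical stabilised by the silyloxy group and ring A); Ir(IV) oxidises this radical to the silyloxocarbenium ion, loss of the silyl group gives the C4 ketone of 11 and the catalyst is returned (radical–polar crossover). The closest known reaction type is the visible-light photoredox α-alkylation of silyl enol ethers with α-bromo-1,3-dicarbonyl compounds to 1,4-dicarbonyl products, a redox-neutral relative of Ce(IV)- or Mn(III)-mediated oxidative enol coupling. In the acidic second stage the MOM ether is lost and the freed phenol oxygen adds to the 4-benzyloxybenzoyl carbonyl in a 6-exo-trig closure to a cyclic hemiketal, which loses water to give the pyranone ring C'' of the flavone; the C3'' centre formed as a mixture in the first stage becomes sp2 in this event. The new C3 stereocentre is controlled by the C2 aryl group, which shields one face of the 2H-chromene so that the radical enters anti to it, and acid-mediated enolisation of the C4 ketone in the second stage can only reinforce the 2,3-trans (diequatorial) arrangement, giving 2S,3R. The step needs radical formation at C3'' alone, which the weak C–Br bond between two carbonyl groups secures in the presence of seven aryl ethers, and pyranone closure in preference to furan closure across the C4/C4'' 1,4-diketone, which the ortho phenol placed for six-ring hemiketal formation should secure.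

**Step 8**
Reactants: 12 (2S,3R)-5,7-bis(benzyloxy)-3-{5,7-bis(benzyloxy)-2-[4-(benzyloxy)phenyl]-4-oxo-4H-chromen-3-yl}-2-[4-(benzyloxy)phenyl]-2,3-dihydro-4H-chromen-4-one
Product: 13 (2S,3R)-5,7-dihydroxy-3-[5,7-dihydroxy-2-(4-hydroxyphenyl)-4-oxo-4H-chromen-3-yl]-2-(4-hydroxyphenyl)-2,3-dihydro-4H-chromen-4-one
Conditions: H2 (1 atm), 10% Pd/C, THF/MeOH, 25 °C
Reagents that add atoms: none
Why: Hydrogenolysis of the six aryl benzyl ethers on palladium under neutral conditions, which leaves the tetrasubstituted C2''=C3'' bond, the C4 ketone and the two stereocentres (no enolate, no ring-opening) as they are.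

**Compound list**
1 | 1-[2,4-bis(benzyloxy)-6-hydroxyphenyl]ethan-1-one | CC(=O)c1c(O)cc(OCc2ccccc2)cc1OCc1ccccc1 | starting material
2 | (E)-1-[2,4-bis(benzyloxy)-6-hydroxyphenyl]-3-(dimethylamino)prop-2-en-1-one | CN(C)/C=C/C(=O)c1c(O)cc(OCc2ccccc2)cc1OCc1ccccc1 | intermediate
3 | 5,7-bis(benzyloxy)-4H-chromen-4-one | O=c1ccoc2cc(OCc3ccccc3)cc(OCc3ccccc3)c12 | intermediate
4 | [4-(benzyloxy)phenyl]boronic acid | OB(O)c1ccc(OCc2ccccc2)cc1 | starting material
5 | (2S)-5,7-bis(benzyloxy)-2-[4-(benzyloxy)phenyl]-2,3-dihydro-4H-chromen-4-one | O=C1C[C@@H](c2ccc(OCc3ccccc3)cc2)Oc2cc(OCc3ccccc3)cc(OCc3ccccc3)c12 | intermediate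
6 | {[(2S)-5,7-bis(benzyloxy)-2-[4-(benzyloxy)phenyl]-2H-chromen-4-yl]oxy}(tert-butyl)dimethylsilane | CC(C)(C)[Si](C)(C)OC1=C[C@@H](c2ccc(OCc3ccccc3)cc2)Oc2cc(OCc3ccccc3)cc(OCc3ccccc3)c12 | intermediate
7 | 1-[2,4-bis(benzyloxy)-6-(methoxymethoxy)phenyl]ethan-1-one | CC(=O)c1c(OCOC)cc(OCc2ccccc2)cc1OCc1ccccc1 | intermediate
8 | methyl 4-(benzyloxy)benzoate | COC(=O)c1ccc(OCc2ccccc2)cc1 | starting material
9 | 1-[2,4-bis(benzyloxy)-6-(methoxymethoxy)phenyl]-3-[4-(benzyloxy)phenyl]propane-1,3-dione | O=C(CC(=O)c1ccc(OCc2ccccc2)cc1)c1c(OCOC)cc(OCc2ccccc2)cc1OCc1ccccc1 | intermediate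
10 | 1-[2,4-bis(benzyloxy)-6-(methoxymethoxy)phenyl]-3-[4-(benzyloxy)phenyl]-2-bromopropane-1,3-dione (racemic) | O=C(C(Br)C(=O)c1ccc(OCc2ccccc2)cc1)c1c(OCOC)cc(OCc2ccccc2)cc1OCc1ccccc1 | intermediate
11 | 1-[2,4-bis(benzyloxy)-6-(methoxymethoxy)phenyl]-3-[4-(benzyloxy)phenyl]-2-{(2S,3R)-5,7-bis(benzyloxy)-2-[4-(benzyloxy)phenyl]-4-oxo-3,4-dihydro-2H-chromen-3-yl}propane-1,3-dione (both epimers at the central carbon of the dione) | O=C1c2c(OCc3ccccc3)cc(OCc3ccccc3)cc2O[C@H](c2ccc(OCc3ccccc3)cc2)[C@H]1C(C(=O)c1ccc(OCc2ccccc2)cc1)C(=O)c1c(OCOC)cc(OCc2ccccc2)cc1OCc1ccccc1 | intermediate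
12 | (2S,3R)-5,7-bis(benzyloxy)-3-{5,7-bis(benzyloxy)-2-[4-(benzyloxy)phenyl]-4-oxo-4H-chromen-3-yl}-2-[4-(benzyloxy)phenyl]-2,3-dihydro-4H-chromen-4-one | O=C1c2c(OCc3ccccc3)cc(OCc3ccccc3)cc2O[C@H](c2ccc(OCc3ccccc3)cc2)[C@H]1c1c(-c2ccc(OCc3ccccc3)cc2)oc2cc(OCc3ccccc3)cc(OCc3ccccc3)c2c1=O | intermediate
13 | (2S,3R)-5,7-dihydroxy-3-[5,7-dihydroxy-2-(4-hydroxyphenyl)-4-oxo-4H-chromen-3-yl]-2-(4-hydroxyphenyl)-2,3-dihydro-4H-chromen-4-one | O=C1c2c(O)cc(O)cc2O[C@H](c2ccc(O)cc2)[C@H]1c1c(-c2ccc(O)cc2)oc2cc(O)cc(O)c2c1=O | target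

**Step count and risks**

Total step count: 8. Longest linear sequence: 5 steps (1, 2, 3, 7, 8 or 4, 5, 6, 7, 8).

Steps most likely to fail:

1. Step 7. Radical addition at the hindered C3 may be slow, so that hydrogen abstraction by the diketonyl radical or protodesilylation of 6 takes over. The C4 cation or the 1,4-diketone may also be diverted into furan closure in the acid stage instead of pyranone closure. The fallback closes the flavone ring before the union and uses a two-electron coupling. It sets out from 10 and 6 and comes back at 12. Bromide 10 with HCl in MeOH/THF should lose the MOM group and cyclodehydrate to 5,7-bis(benzyloxy)-2-[4-(benzyloxy)phenyl]-3-bromo-4H-chromen-4-one F1. This vinyl bromide is then joined to enol silane 6 by palladium-catalysed α-arylation through the tin enolate (Pd2(dba)3, P(t-Bu)3, Bu3SnF, CsF, toluene, 85 °C), which gives 12 directly, with C3 again ending trans to the C2 aryl group.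

2. Step 2. Insertion of the electron-rich, 5-substituted chromone into the aryl–rhodium bond may be sluggish, and reversible ring-opening may erode the enantiomeric purity. The fallback replaces asymmetric catalysis by ring closure and resolution. It sets out from 1 and comes back at 5. Claisen–Schmidt condensation of 1 with 4-(benzyloxy)benzaldehyde (KOH, EtOH) gives (E)-1-[2,4-bis(benzyloxy)-6-hydroxyphenyl]-3-[4-(benzyloxy)phenyl]prop-2-en-1-one F2. Oxa-Michael cyclisation (NaOAc, EtOH, reflux) gives racemic 5,7-bis(benzyloxy)-2-[4-(benzyloxy)phenyl]-2,3-dihydro-4H-chromen-4-one F3. Chromatography on a chiral stationary phase then gives 5, and (2R)-5,7-bis(benzyloxy)-2-[4-(benzyloxy)phenyl]-2,3-dihydro-4H-chromen-4-one F4 is returned to the racemate through F2 with base.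

3. Step 8. Over-reduction may occur (hydrogenolysis of the benzylic C2–O1 bond or reduction of the C4 ketone) before the hindered 5-O-benzyl groups are removed. The fallback removes the benzyl groups by Lewis acid instead of hydrogen. It sets out from 12 and comes back at 13. BCl3 with pentamethylbenzene as cation scavenger in CH2Cl2 at −78 °C should cleave all six ethers without touching the ring C ether bond or the ketones.

Further compounds
F1 | step 7 | 5,7-bis(benzyloxy)-2-[4-(benzyloxy)phenyl]-3-bromo-4H-chromen-4-one | O=c1c(Br)c(-c2ccc(OCc3ccccc3)cc2)oc2cc(OCc3ccccc3)cc(OCc3ccccc3)c12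
F2 | step 2 | (E)-1-[2,4-bis(benzyloxy)-6-hydroxyphenyl]-3-[4-(benzyloxy)phenyl]prop-2-en-1-one | O=C(/C=C/c1ccc(OCc2ccccc2)cc1)c1c(O)cc(OCc2ccccc2)cc1OCc1ccccc1
F3 | step 2 | racemic 5,7-bis(benzyloxy)-2-[4-(benzyloxy)phenyl]-2,3-dihydro-4H-chromen-4-one | O=C1CC(c2ccc(OCc3ccccc3)cc2)Oc2cc(OCc3ccccc3)cc(OCc3ccccc3)c12
F4 | step 2 | (2R)-5,7-bis(benzyloxy)-2-[4-(benzyloxy)phenyl]-2,3-dihydro-4H-chromen-4-one | O=C1C[C@H](c2ccc(OCc3ccccc3)cc2)Oc2cc(OCc3ccccc3)cc(OCc3ccccc3)c12
F0 | step 8 | none | none
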